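**Plan**

1. Cuts: the disubstituted alkene of the diene next to ring A (Julia–Kocienski olefination of a ring A sulfone with a ring B dienal); in ring A (the methylenecyclohexane: a1 = C(=CH2), a2 and a3 = the CH2–CH2 pair, a4 = CHMe, a5 = CMe2, a6 = CH carrying the chain) the a2–a3 bond; in ring B (the cyclohexanol) the enal C=C and the two C–C bonds at the vicinal tertiary/quaternary pair.
2. Ring A feature: a1 is a masked ketone and a2 is an unsubstituted CH2 beside it, so ring A is the one-carbon homologue of a cis-2,4-disubstituted 3,3-dimethylcyclopentanone. That temporary five-membered ring is the skeleton of α-campholenic aldehyde; it is opened at a1–a3 while the six-membered ring closes at a2–a3 (diazoalkane ring expansion), then a1 is methylenated.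
3. Ring B: three-component conjugate addition/allylation on a quinone-monoketal-derived enone, methyl addition to the ketone, then an eight-membered lactone through the hydroxypropyl oxygen (temporary ring) that fixes the tetrasubstituted enal geometry.
4. Forward order: ring A sulfone (steps 1–10), ring B dienal (steps 11–22), union and end game (steps 23–25).
5. Stereochemistry: a6 from the chiral pool, a4 by hydrogenation anti to the a6 substituent; ring B tertiary centre by ligand-controlled copper catalysis, quaternary centre by trans alkylation, carbinol by substrate-controlled addition; alkene geometries from the lactone ring, the stabilized ylide and the Julia–Kocienski step.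

Key step: step 6

Assumption: (S)-α-campholenic aldehyde is bought in high enantiomeric purity (it is also the ZnBr2 rearrangement product of commercial α-pinene oxide), and the Grignard and ylide reagents named below are bought or made beforehand.

**Ring A sulfone**

Step 1
Reactants: 1 (S)-α-campholenic aldehyde
Product: 2 2-[(1S)-2,2,3-trimethylcyclopent-3-en-1-yl]acetic acid
Conditions: NaClO2, NaH2PO4, 2-methylbut-2-ene, t-BuOH/H2O, 0 °C → rt
Reagents that add atoms: sodium chlorite, [Na+].[O-]Cl=O
Why: Pinnick oxidation is selective for the aldehyde, the scavenger removes HOCl before it can touch the trisubstituted alkene, and the stereocenter is not α to the carbonyl.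

Step 2
Reactants: 2 2-[(1S)-2,2,3-trimethylcyclopent-3-en-1-yl]acetic acid
Product: 5 [(1R)-2,2,3-trimethylcyclopent-3-en-1-yl]methanol, via Barton ester 3 (not isolated), via hydroperoxide 4 (not isolated)
Conditions: N-hydroxypyridine-2-thione, DCC, cat. DMAP, CH2Cl2, dark, rt; then O2, t-BuSH, PhMe, W lamp, 0 °C; then P(OMe)3
Reagents that add atoms: dioxygen, O=O
Why: Barton radical decarboxylation with oxygen trapping (decarboxylative hydroxylation) excises the extra carboxyl carbon through a primary radical, so the adjacent stereocenter is never planarized.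

Step 3
Reactants: 5 [(1R)-2,2,3-trimethylcyclopent-3-en-1-yl]methanol
Product: 6 tert-butyl(diphenyl){[(1R)-2,2,3-trimethylcyclopent-3-en-1-yl]methoxy}silane
Conditions: TBDPSCl, imidazole, DMF, rt
Reagents that add atoms: tert-butyl(chloro)diphenylsilane, CC(C)(C)[Si](Cl)(c1ccccc1)c1ccccc1
Why: Standard silylation gives a robust ether that is a poor leaving group, which matters once it sits β to a ketone.

Step 4
Reactants: 6 tert-butyl(diphenyl){[(1R)-2,2,3-trimethylcyclopent-3-en-1-yl]methoxy}silane
Product: 7 (5R)-5-{[tert-butyl(diphenyl)silyl]oxymethyl}-3,4,4-trimethylcyclopent-2-en-1-one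
Conditions: Rh2(cap)4 (dirhodium tetracaprolactamate, 1 mol%), t-BuOOH (70% aq.), K2CO3, CH2Cl2, rt
Reagents that add atoms: tert-butyl hydroperoxide, CC(C)(C)OO
Why: Catalytic allylic oxidation attacks the only allylic ring CH2 (the other allylic ring position is quaternary) and gives the conjugated cyclopentenone whose carbonyl carbon becomes a1.

Step 5
Reactants: 7 (5R)-5-{[tert-butyl(diphenyl)silyl]oxymethyl}-3,4,4-trimethylcyclopent-2-en-1-one
Product: 8 (2R,4S)-2-{[tert-butyl(diphenyl)silyl]oxymethyl}-3,3,4-trimethylcyclopentan-1-one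
Conditions: H2 (1 atm), Pd/C (palladium on carbon), EtOAc, rt
Reagents that add atoms: none
Why: Heterogeneous hydrogenation should add H2 to the enone from the face opposite the silyloxymethyl group, which puts the new methyl-bearing center (a4) cis to that group (substrate control by a6).

Step 6
Reactants: 8 (2R,4S)-2-{[tert-butyl(diphenyl)silyl]oxymethyl}-3,3,4-trimethylcyclopentan-1-one
Product: 10 (2R,4S)-2-{[tert-butyl(diphenyl)silyl]oxymethyl}-3,3,4-trimethylcyclohexan-1-one, via α-silyl ketone 9 (not isolated)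
Conditions: TMSCHN2 (1.3 equiv), Sc(OTf)3 (10 mol%), PhMe/CH2Cl2, −78 → −20 °C; then 1 M HCl, THF, 0 °C
Reagents that add atoms: (trimethylsilyl)diazomethane, C[Si](C)(C)C=[N+]=[N-]
Why: The Lewis-acid-activated ketone adds the diazo carbon (the future a2) to a1, and loss of N2 drives a 1,2-shift of the ring CH2 (a3) from a1 to a2, so the six-membered ring closes at a2–a3 as the five-membered ring opens; acid then removes the silyl group from a2. The closest known reaction type is the diazoalkane homologation of cycloalkanones (Tiffeneau–Demjanov-type ring enlargement). The ring is closed by a 1,2-alkyl shift onto the carbon that loses N2, not by an exo or endo cyclization of a chain. No stereocenter is created in the isolated product (the silyl-bearing carbon is transient); a4 is remote and a6, though α to the ketone, should keep its configuration under non-basic, low-temperature conditions. The selectivity needed is migration of the CH2 over the substituted α-carbon a6 and a single insertion. The first should follow from the bulky silyl group turning away from the neopentyl-type a6 in the adduct, which places N2 antiperiplanar to the CH2, and the second from the α-silyl ketone being too hindered to react again.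

Step 7
Reactants: 10 (2R,4S)-2-{[tert-butyl(diphenyl)silyl]oxymethyl}-3,3,4-trimethylcyclohexan-1-one
Product: 11 tert-butyl(diphenyl){[(1R,3S)-2,2,3-trimethyl-6-methylidenecyclohexyl]methoxy}silane
Conditions: Zn, CH2Br2, TiCl4, THF/CH2Cl2, 0 °C → rt
Reagents that add atoms: dibromomethane, BrCBr
Why: Takai–Lombardo methylenation is non-basic, so the α-stereocenter with its β-silyloxy group should neither epimerize nor eliminate while the exocyclic methylene is installed.

Step 8
Reactants: 11 tert-butyl(diphenyl){[(1R,3S)-2,2,3-trimethyl-6-methylidenecyclohexyl]methoxy}silane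
Product: 12 [(1R,3S)-2,2,3-trimethyl-6-methylidenecyclohexyl]methanol
Conditions: Bu4NF, THF, rt
Reagents that add atoms: none
Why: Fluoride desilylation frees the primary alcohol without affecting the exocyclic alkene.

Step 9
Reactants: 12 [(1R,3S)-2,2,3-trimethyl-6-methylidenecyclohexyl]methanol
Product: 13 1-phenyl-5-({[(1R,3S)-2,2,3-trimethyl-6-methylidenecyclohexyl]methyl}sulfanyl)-1H-tetrazole
Conditions: 1-phenyl-1H-tetrazole-5-thiol, PPh3, DIAD, THF, 0 °C → rt
Reagents that add atoms: 1-phenyl-1H-tetrazole-5-thiol, Sc1nnnn1-c1ccccc1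
Why: Mitsunobu thioetherification displaces the primary hydroxyl under neutral conditions that leave the allylic ring CH stereocenter alone.

Step 10
Reactants: 13 1-phenyl-5-({[(1R,3S)-2,2,3-trimethyl-6-methylidenecyclohexyl]methyl}sulfanyl)-1H-tetrazole
Product: 14 1-phenyl-5-({[(1R,3S)-2,2,3-trimethyl-6-methylidenecyclohexyl]methyl}sulfonyl)-1H-tetrazole
Conditions: (NH4)6Mo7O24·4H2O (cat.), 30% H2O2, EtOH, 0 °C → rt
Reagents that add atoms: hydrogen peroxide, OO
Why: Molybdate-catalyzed peroxide oxidation takes the sulfide to the sulfone much faster than it epoxidizes an unactivated 1,1-disubstituted alkene.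

**Ring B dienal**

Step 11
Reactants: 15 4-methoxy-2-methylphenol
Product: 16 4,4-dimethoxy-2-methylcyclohexa-2,5-dien-1-one
Conditions: PhI(OAc)2, MeOH, 0 °C
Reagents that add atoms: methanol, CO
Why: Oxidative dearomatization of a para-alkoxyphenol in methanol gives the quinone monoketal directly.

Step 12
Reactants: 16 4,4-dimethoxy-2-methylcyclohexa-2,5-dien-1-one
Product: 17 4,4-dimethoxy-2-methylcyclohex-2-en-1-one
Conditions: H2 (1 atm), RhCl(PPh3)3 (cat.), PhH/EtOH, rt
Reagents that add atoms: none
Why: Homogeneous hydrogenation with RhCl(PPh3)3 reduces the less substituted of the two enone double bonds and leaves the methyl-bearing one.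

Step 13
Reactants: 17 4,4-dimethoxy-2-methylcyclohex-2-en-1-one
Product: 19 (2S,3S)-3-{3-[tert-butyl(dimethyl)silyl]oxypropyl}-4,4-dimethoxy-2-methyl-2-(prop-2-en-1-yl)cyclohexan-1-one, via magnesium enolate 18 (not isolated)
Conditions: TBSO(CH2)3MgBr (1.3 equiv), CuBr·SMe2 (5 mol%), Josiphos-type diphosphine (6 mol%; the enantiomer that delivers the 3S adduct), t-BuOMe, −78 °C; then allyl iodide, DMPU, −78 → 0 °C
Reagents that add atoms: [3-(tert-butyldimethylsilyloxy)propyl]magnesium bromide, CC(C)(C)[Si](C)(C)OCCC[Mg]Br; allyl iodide, C=CCI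
Why: Copper-catalyzed asymmetric conjugate addition sets the tertiary center under ligand control, and the regiodefined enolate is C-allylated anti to the new β-substituent (tandem conjugate addition–enolate alkylation, a three-component coupling), giving the quaternary center with allyl and side chain trans.

Step 14
Reactants: 19 (2S,3S)-3-{3-[tert-butyl(dimethyl)silyl]oxypropyl}-4,4-dimethoxy-2-methyl-2-(prop-2-en-1-yl)cyclohexan-1-one
Product: 20 (1S,2S,3S)-3-{3-[tert-butyl(dimethyl)silyl]oxypropyl}-4,4-dimethoxy-1,2-dimethyl-2-(prop-2-en-1-yl)cyclohexan-1-ol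
Conditions: MeLi, CeCl3, THF, −78 °C
Reagents that add atoms: methyllithium, [Li]C
Why: The non-basic organocerium reagent adds to the hindered ketone and should approach anti to the side chain at C3, which is syn-axial to one carbonyl face, so the methyl enters cis to the allyl group and the hydroxyl ends cis to the ring methyl.

Step 15
Reactants: 20 (1S,2S,3S)-3-{3-[tert-butyl(dimethyl)silyl]oxypropyl}-4,4-dimethoxy-1,2-dimethyl-2-(prop-2-en-1-yl)cyclohexan-1-ol
Product: 21 (2S,3S,4S)-4-hydroxy-2-(3-hydroxypropyl)-3,4-dimethyl-3-(prop-2-en-1-yl)cyclohexan-1-one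
Conditions: 1 M HCl, THF, 0 °C → rt
Reagents that add atoms: water, O
Why: Mild aqueous acid hydrolyses the dimethyl ketal and the primary silyl ether together, and should be too mild to enolize the hindered α-stereocenter of the new ketone.

Step 16
Reactants: 21 (2S,3S,4S)-4-hydroxy-2-(3-hydroxypropyl)-3,4-dimethyl-3-(prop-2-en-1-yl)cyclohexan-1-one
Product: 22 3-[(1S,2S,3S)-3-hydroxy-2,3-dimethyl-6-oxo-2-(prop-2-en-1-yl)cyclohexyl]propyl 2-bromopropanoate
Conditions: 2-bromopropanoyl bromide, pyridine, CH2Cl2, −40 °C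
Reagents that add atoms: 2-bromopropanoyl bromide, CC(Br)C(Br)=O
Why: Acylation is selective for the primary hydroxyl over the hindered tertiary one and attaches the three enal carbons to the side-chain oxygen as a tether.

Step 17
Reactants: 22 3-[(1S,2S,3S)-3-hydroxy-2,3-dimethyl-6-oxo-2-(prop-2-en-1-yl)cyclohexyl]propyl 2-bromopropanoate
Product: 25 ring B-fused eight-membered α,β-unsaturated lactone (endocyclic tetrasubstituted C=C), via samarium aldolate 23 (not isolated), via β-acetoxy lactone 24 (not isolated)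
Conditions: SmI2 (2.5 equiv), THF (0.005 M), −78 → 0 °C; Ac2O, 0 °C; then DBU, rt
Reagents that add atoms: none
Why: The samarium Reformatsky reaction closes the medium-ring lactone onto the ring ketone, the samarium alkoxide alone is acetylated in situ, and E1cB elimination then gives the conjugated alkene, which inside an eight-membered ring must hold the ring CH and the carbonyl carbon cis, the geometry of the target enal.

Step 18
Reactants: 25 ring B-fused eight-membered α,β-unsaturated lactone
Product: 26 (1S,2S,3R,4Z)-4-(1-hydroxypropan-2-ylidene)-3-(3-hydroxypropyl)-1,2-dimethyl-2-(prop-2-en-1-yl)cyclohexan-1-ol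
Conditions: i-Bu2AlH (excess), CH2Cl2, −78 → 0 °C; KNaC4H4O6 (aq.)
Reagents that add atoms: none
Why: 1,2-Reduction of the unsaturated lactone opens the temporary ring to the allylic alcohol and the hydroxypropyl chain with the alkene geometry unchanged.

Step 19
Reactants: 26 (1S,2S,3R,4Z)-4-(1-hydroxypropan-2-ylidene)-3-(3-hydroxypropyl)-1,2-dimethyl-2-(prop-2-en-1-yl)cyclohexan-1-ol
Product: 27 tris(triethylsilyl) ether of 26
Conditions: Et3SiOTf (3.6 equiv), 2,6-lutidine, CH2Cl2, −78 → 0 °C
Reagents that add atoms: triethylsilyl trifluoromethanesulfonate, CC[Si](CC)(CC)OS(=O)(=O)C(F)(F)F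
Why: The silyl triflate protects both primary hydroxyls and the hindered tertiary one, so no acidic proton remains for the later carbanion step.

Step 20
Reactants: 27 tris(triethylsilyl) ether of 26
Product: 29 primary alcohol from anti-Markovnikov hydration of the allyl group of 27, via alkylborane 28 (not isolated)
Conditions: 9-BBN, THF, rt; then NaOH, H2O2, 0 °C
Reagents that add atoms: hydrogen peroxide, OO
Why: Hydroboration–oxidation with the bulky borane takes the terminal alkene only, leaving the tetrasubstituted alkene.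

Step 21
Reactants: 29 primary alcohol from 27
Product: 30 aldehyde (3-oxopropyl side chain on the quaternary carbon)
Conditions: Dess–Martin periodinane, NaHCO3, CH2Cl2, rt
Reagents that add atoms: none
Why: Buffered Dess–Martin oxidation gives the aldehyde without loss of the silyl ethers.

Step 22
Reactants: 30 aldehyde
Product: 31 (E)-2-methyl-2-enal (dienal partner)
Conditions: Ph3P=C(CH3)CHO, PhMe, 90 °C
Reagents that add atoms: 2-(triphenyl-λ5-phosphanylidene)propanal, CC(C=O)=P(c1ccccc1)(c1ccccc1)c1ccccc1
Why: Wittig olefination with the stabilized ylide gives the trisubstituted (E)-enal under thermodynamic control of the oxaphosphetane.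

**Union and end game**

Step 23
Reactants: 14 ring A sulfone; 31 (E)-2-methyl-2-enal
Product: 32 tris(triethylsilyl) ether of the coupled (E,E)-diene
Conditions: 14, KN(SiMe3)2, DME, −60 °C; then 31, −60 °C → rt
Reagents that add atoms: none
Why: Julia–Kocienski olefination (addition, Smiles rearrangement, loss of SO2 and tetrazolate) joins the fragments as the (E)-disubstituted alkene, and the β-branched sulfone anion is not expected to disturb the neighbouring allylic stereocenter.

Step 24
Reactants: 32 tris(triethylsilyl) ether of the coupled diene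
Product: 33 triol (allylic alcohol precursor of the target)
Conditions: HF·pyridine, pyridine, THF, 0 °C → rt
Reagents that add atoms: none
Why: Buffered fluoride removes all three silyl groups under conditions mild enough for the skipped triene.

Step 25
Reactants: 33 triol
Product: 34 CNP0155943.1
Conditions: activated MnO2, CH2Cl2, rt
Reagents that add atoms: none
Why: MnO2 oxidizes only the allylic primary alcohol to the enal, leaving the saturated primary and the tertiary hydroxyls.

**Compound list**

1 | (S)-α-campholenic aldehyde, 2-[(1S)-2,2,3-trimethylcyclopent-3-en-1-yl]acetaldehyde | C1C=C(C)C(C)(C)[C@@H]1CC=O | starting material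
2 | 2-[(1S)-2,2,3-trimethylcyclopent-3-en-1-yl]acetic acid | C1C=C(C)C(C)(C)[C@@H]1CC(=O)O | intermediate
3 | Barton ester, 2-thioxopyridin-1(2H)-yl 2-[(1S)-2,2,3-trimethylcyclopent-3-en-1-yl]acetate | C1C=C(C)C(C)(C)[C@@H]1CC(=O)ON1C=CC=CC1=S | intermediate
4 | [(1R)-2,2,3-trimethylcyclopent-3-en-1-yl]methyl hydroperoxide | C1C=C(C)C(C)(C)[C@@H]1COO | intermediate
5 | [(1R)-2,2,3-trimethylcyclopent-3-en-1-yl]methanol | C1C=C(C)C(C)(C)[C@@H]1CO | intermediate
6 | tert-butyl(diphenyl){[(1R)-2,2,3-trimethylcyclopent-3-en-1-yl]methoxy}silane | C1C=C(C)C(C)(C)[C@@H]1CO[Si](c1ccccc1)(c1ccccc1)C(C)(C)C | intermediate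
7 | (5R)-5-{[tert-butyl(diphenyl)silyl]oxymethyl}-3,4,4-trimethylcyclopent-2-en-1-one | O=C1C=C(C)C(C)(C)[C@@H]1CO[Si](c1ccccc1)(c1ccccc1)C(C)(C)C | intermediate
8 | (2R,4S)-2-{[tert-butyl(diphenyl)silyl]oxymethyl}-3,3,4-trimethylcyclopentan-1-one (2,4-cis) | O=C1C[C@H](C)C(C)(C)[C@@H]1CO[Si](c1ccccc1)(c1ccccc1)C(C)(C)C | intermediate
9 | (4S,6R)-6-{[tert-butyl(diphenyl)silyl]oxymethyl}-4,5,5-trimethyl-2-(trimethylsilyl)cyclohexan-1-one (either epimer at C2) | O=C1C([Si](C)(C)C)C[C@H](C)C(C)(C)[C@@H]1CO[Si](c1ccccc1)(c1ccccc1)C(C)(C)C | intermediate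
10 | (2R,4S)-2-{[tert-butyl(diphenyl)silyl]oxymethyl}-3,3,4-trimethylcyclohexan-1-one (2,4-cis) | O=C1CC[C@H](C)C(C)(C)[C@@H]1CO[Si](c1ccccc1)(c1ccccc1)C(C)(C)C | intermediate
11 | tert-butyl(diphenyl){[(1R,3S)-2,2,3-trimethyl-6-methylidenecyclohexyl]methoxy}silane | C=C1CC[C@H](C)C(C)(C)[C@@H]1CO[Si](c1ccccc1)(c1ccccc1)C(C)(C)C | intermediate
12 | [(1R,3S)-2,2,3-trimethyl-6-methylidenecyclohexyl]methanol | C=C1CC[C@H](C)C(C)(C)[C@@H]1CO | intermediate
13 | 1-phenyl-5-({[(1R,3S)-2,2,3-trimethyl-6-methylidenecyclohexyl]methyl}sulfanyl)-1H-tetrazole | C=C1CC[C@H](C)C(C)(C)[C@@H]1CSc1nnnn1-c1ccccc1 | intermediate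
14 | 1-phenyl-5-({[(1R,3S)-2,2,3-trimethyl-6-methylidenecyclohexyl]methyl}sulfonyl)-1H-tetrazole | C=C1CC[C@H](C)C(C)(C)[C@@H]1CS(=O)(=O)c1nnnn1-c1ccccc1 | intermediate
15 | 4-methoxy-2-methylphenol | COc1ccc(O)c(C)c1 | starting material
16 | 4,4-dimethoxy-2-methylcyclohexa-2,5-dien-1-one | COC1(OC)C=CC(=O)C(C)=C1 | intermediate
17 | 4,4-dimethoxy-2-methylcyclohex-2-en-1-one | COC1(OC)CCC(=O)C(C)=C1 | intermediate
18 | bromomagnesium enolate of (3S)-3-{3-[tert-butyl(dimethyl)silyl]oxypropyl}-4,4-dimethoxy-2-methylcyclohexanone | CC1=C(O[Mg]Br)CCC(OC)(OC)[C@H]1CCCO[Si](C)(C)C(C)(C)C | intermediate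
19 | (2S,3S)-3-{3-[tert-butyl(dimethyl)silyl]oxypropyl}-4,4-dimethoxy-2-methyl-2-(prop-2-en-1-yl)cyclohexan-1-one (allyl and side chain trans) | C=CC[C@@]1(C)[C@H](CCCO[Si](C)(C)C(C)(C)C)C(OC)(OC)CCC1=O | intermediate
20 | (1S,2S,3S)-3-{3-[tert-butyl(dimethyl)silyl]oxypropyl}-4,4-dimethoxy-1,2-dimethyl-2-(prop-2-en-1-yl)cyclohexan-1-ol | C=CC[C@@]1(C)[C@H](CCCO[Si](C)(C)C(C)(C)C)C(OC)(OC)CC[C@]1(C)O | intermediate
21 | (2S,3S,4S)-4-hydroxy-2-(3-hydroxypropyl)-3,4-dimethyl-3-(prop-2-en-1-yl)cyclohexan-1-one | C=CC[C@@]1(C)[C@H](CCCO)C(=O)CC[C@]1(C)O | intermediate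
22 | 3-[(1S,2S,3S)-3-hydroxy-2,3-dimethyl-6-oxo-2-(prop-2-en-1-yl)cyclohexyl]propyl 2-bromopropanoate (both epimers at CHBr) | C=CC[C@@]1(C)[C@H](CCCOC(=O)C(C)Br)C(=O)CC[C@]1(C)O | intermediate
23 | diiodosamarium alkoxide of the eight-membered β-hydroxy lactone (new carbinol and α-methyl centers undefined) | C=CC[C@@]1(C)[C@H](CCCOC(=O)C2C)C2(O[Sm](I)I)CC[C@]1(C)O | intermediate
24 | eight-membered β-acetoxy lactone | C=CC[C@@]1(C)[C@H](CCCOC(=O)C2C)C2(OC(C)=O)CC[C@]1(C)O | intermediate
25 | ring B-fused 3-methyl-5,6,7,8-tetrahydro-2H-oxocin-2-one: eight-membered lactone from the side-chain oxygen to the enoate carbonyl, endocyclic tetrasubstituted C=C, free tertiary alcohol, allyl/methyl quaternary center | C=CC[C@@]1(C)[C@H](CCCOC2=O)/C(=C2/C)CC[C@]1(C)O | intermediate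
26 | (1S,2S,3R,4Z)-4-(1-hydroxypropan-2-ylidene)-3-(3-hydroxypropyl)-1,2-dimethyl-2-(prop-2-en-1-yl)cyclohexan-1-ol | C=CC[C@@]1(C)[C@H](CCCO)/C(=C(/C)CO)CC[C@]1(C)O | intermediate
27 | tris(triethylsilyl) ether of 26 | C=CC[C@@]1(C)[C@H](CCCO[Si](CC)(CC)CC)/C(=C(/C)CO[Si](CC)(CC)CC)CC[C@]1(C)O[Si](CC)(CC)CC | intermediate
28 | B-alkyl-9-borabicyclo[3.3.1]nonane from 27 (boron on the terminal carbon of the former allyl group) | C1CC2CCCC(C1)B2CCC[C@@]1(C)[C@H](CCCO[Si](CC)(CC)CC)/C(=C(/C)CO[Si](CC)(CC)CC)CC[C@]1(C)O[Si](CC)(CC)CC | intermediate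
29 | primary alcohol: 27 with the allyl group turned into 3-hydroxypropyl | OCCC[C@@]1(C)[C@H](CCCO[Si](CC)(CC)CC)/C(=C(/C)CO[Si](CC)(CC)CC)CC[C@]1(C)O[Si](CC)(CC)CC | intermediate
30 | aldehyde: 27 with the allyl group turned into 3-oxopropyl | O=CCC[C@@]1(C)[C@H](CCCO[Si](CC)(CC)CC)/C(=C(/C)CO[Si](CC)(CC)CC)CC[C@]1(C)O[Si](CC)(CC)CC | intermediate
31 | (E)-2-methyl-2-enal: 30 extended by the CH=C(CH3)CHO unit | O=C/C(C)=C/CC[C@@]1(C)[C@H](CCCO[Si](CC)(CC)CC)/C(=C(/C)CO[Si](CC)(CC)CC)CC[C@]1(C)O[Si](CC)(CC)CC | intermediate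
32 | tris(triethylsilyl) ether of the coupled (E,E)-diene | C=C1CC[C@H](C)C(C)(C)[C@@H]1/C=C/C(C)=C/CC[C@@]2(C)[C@H](CCCO[Si](CC)(CC)CC)/C(=C(/C)CO[Si](CC)(CC)CC)CC[C@]2(C)O[Si](CC)(CC)CC | intermediate
33 | triol: the target with CH2OH in place of CHO | C=C1CC[C@H](C)C(C)(C)[C@@H]1/C=C/C(C)=C/CC[C@@]2(C)[C@H](CCCO)/C(=C(/C)CO)CC[C@]2(C)O | intermediate
34 | CNP0155943.1 | C=C1CC[C@H](C)C(C)(C)[C@@H]1/C=C/C(C)=C/CC[C@@]1(C)[C@H](CCCO)/C(=C(/C)C=O)CC[C@]1(C)O | target

**Step count and risks**

Total step count: 25.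
Longest linear sequence: 15 steps (steps 11–25, from 4-methoxy-2-methylphenol); the ring A branch is 10 steps before the union.

Steps most likely to fail:

1. Step 17. The medium-ring Reformatsky closure may lose to intermolecular coupling or simple reductive loss of bromine, and the ring ketone may epimerize at its α-center before it is trapped. Fallback: from 21, silylate the primary hydroxyl (TBSCl, imidazole) to the keto silyl ether F8. Treat F8 with the lithium enolate of ethyl 2-(trimethylsilyl)propanoate (excess, THF, −78 °C → rt, Peterson olefination) and separate the geometric isomers by chromatography to obtain the (Z)-enoate F9; the other isomer is recycled by photoisomerization (PhSSPh, light). Reduce F9 with i-Bu2AlH to the allylic alcohol F10 and desilylate with Bu4NF to rejoin the route at 26.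

2. Step 13. Face selection by the chiral copper catalyst may be weak on this hindered α-methyl enone, and the magnesium enolate may O-allylate or fail to alkylate. Fallback: from 17, exchange the ketal with (2R,3R)-butane-2,3-diol (PPTS, PhH, reflux) to the chiral spiroketal enone F5. Add the same Grignard reagent with stoichiometric CuI and TMSCl, regenerate the lithium enolate with MeLi and allylate (allyl iodide, HMPA), then separate the diastereomers by chromatography to obtain the ketal F6. Add MeLi/CeCl3 to give the tertiary alcohol F7, and hydrolyse with aqueous HCl to rejoin the route at 21.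

3. Step 6. The more substituted α-carbon may migrate in competition, or a second insertion may follow the first. Fallback: from 8, enolize kinetically toward the ring CH2 (LiN(i-Pr)2, TMSCl, THF, −78 °C) to the trimethylsilyl enol ether F1. Ozonize and reduce (O3, CH2Cl2/MeOH, −78 °C; NaBH4) to the six-membered lactone F2, add one equivalent of MeLi (THF, −78 °C) to give the hydroxy methyl ketone F3, and convert the alcohol to the iodide F4 (I2, PPh3, imidazole). Intramolecular alkylation of the kinetic methyl-ketone enolate (LiN(i-Pr)2, THF, −78 °C → rt) closes the same a2–a3 bond and rejoins the route at 10.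

**Further compounds**

F1 | step 6 | kinetic trimethylsilyl enol ether of 8 (double bond toward the ring CH2) | C[Si](C)(C)OC1=C[C@H](C)C(C)(C)[C@@H]1CO[Si](c1ccccc1)(c1ccccc1)C(C)(C)C
F2 | step 6 | 3-{[tert-butyl(diphenyl)silyl]oxymethyl}-4,4,5-trimethyloxan-2-one (3,5-cis, centers as in 8) | O=C1OC[C@H](C)C(C)(C)[C@@H]1CO[Si](c1ccccc1)(c1ccccc1)C(C)(C)C
F3 | step 6 | 3-{[tert-butyl(diphenyl)silyl]oxymethyl}-6-hydroxy-4,4,5-trimethylhexan-2-one (centers as in 8) | OC[C@H](C)C(C)(C)[C@@H](C(C)=O)CO[Si](c1ccccc1)(c1ccccc1)C(C)(C)C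
F4 | step 6 | 3-{[tert-butyl(diphenyl)silyl]oxymethyl}-6-iodo-4,4,5-trimethylhexan-2-one (centers as in 8) | IC[C@H](C)C(C)(C)[C@@H](C(C)=O)CO[Si](c1ccccc1)(c1ccccc1)C(C)(C)C
F5 | step 13 | (2R,3R)-2,3,7-trimethyl-1,4-dioxaspiro[4.5]dec-6-en-8-one | C[C@H]1OC2(CCC(=O)C(C)=C2)O[C@@H]1C
F6 | step 13 | (2R,3R)-butane-2,3-diyl ketal analogue of 19 | C=CC[C@@]1(C)[C@H](CCCO[Si](C)(C)C(C)(C)C)C2(O[C@H](C)[C@@H](C)O2)CCC1=O
F7 | step 13 | (2R,3R)-butane-2,3-diyl ketal analogue of 20 | C=CC[C@@]1(C)[C@H](CCCO[Si](C)(C)C(C)(C)C)C2(O[C@H](C)[C@@H](C)O2)CC[C@]1(C)O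
F8 | step 17 | primary tert-butyldimethylsilyl ether of 21 | C=CC[C@@]1(C)[C@H](CCCO[Si](C)(C)C(C)(C)C)C(=O)CC[C@]1(C)O
F9 | step 17 | ethyl (Z)-2-(cyclohexylidene)propanoate from F8 (ester cis to the ring CH) | C=CC[C@@]1(C)[C@H](CCCO[Si](C)(C)C(C)(C)C)/C(=C(/C)C(=O)OCC)CC[C@]1(C)O
F10 | step 17 | allylic alcohol from F9 (primary silyl ether of 26) | C=CC[C@@]1(C)[C@H](CCCO[Si](C)(C)C(C)(C)C)/C(=C(/C)CO)CC[C@]1(C)O
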